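**Retrosynthetic overview**

1. The route rests on the benzaldehyde ring (C1 CHO, C2 side chain, C3 OH, C4 OMe, C5 H, C6 OH). The oxygens at C4 and C6 sit meta to each other across C5–H, so the ring is a masked cyclohexane-1,3-dione with a carboxyl-level carbon on C1 and the chain on C2.
2. Late stage: the aldehyde is unveiled by DDQ from an ArCH2OMe group after the silyl-to-acetyl exchange, and the two benzyl ethers are removed last. C3–OH comes from Elbs para-hydroxylation of the C6 phenol, O4 is methylated selectively, and the arene comes from the dione by bromination–dehydrobromination.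
3. The only ring is formed once, by a Michael–Claisen annulation of dimethyl malonate with (R,E)-6-silyloxyheptadec-3-en-2-one, which makes C1–C2 and C5–C6.
4. The enone comes from (R)-3-hydroxytetradecanoic acid by esterification, silylation, half-reduction and Wittig olefination. The single stereocentre is taken from the chiral pool and no bond to it is broken.

Key step: step 5

Remark: the side-chain oxygen is carried as a tert-butyldiphenylsilyl ether rather than a smaller silyl ether because steps 6 and 8 pass through HBr and aqueous acid, and the acetate is installed while the C1 carbon is still a benzylic methyl ether because a free 2-hydroxyalkyl group ortho to the aldehyde would close to a six-membered lactol.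

**Route**

Step 1
Reactants: 1 (R)-3-hydroxytetradecanoic acid
Product: 2 methyl (R)-3-hydroxytetradecanoate
Conditions: MeOH, H2SO4 (cat.), reflux
Reagents that add atoms: methanol, CO
Why: Fischer esterification of the acid should proceed cleanly, and the carbinol stereocentre takes no part.

Step 2
Reactants: 2 methyl (R)-3-hydroxytetradecanoate
Product: 3 methyl (R)-3-(tert-butyldiphenylsilyloxy)tetradecanoate
Conditions: tert-butylchlorodiphenylsilane, imidazole, DMAP (cat.), DMF, rt
Reagents that add atoms: tert-butylchlorodiphenylsilane, CC(C)(C)[Si](Cl)(c1ccccc1)c1ccccc1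
Why: Imidazole-promoted silylation of the secondary alcohol gives an ether that should tolerate alkoxide, hydride, HBr and dilute aqueous acid in the later steps.

Step 3
Reactants: 3 methyl (R)-3-(tert-butyldiphenylsilyloxy)tetradecanoate
Product: 4 (R)-3-(tert-butyldiphenylsilyloxy)tetradecanal
Conditions: iBu2AlH (1.1 equiv), CH2Cl2, −78 °C; MeOH quench, aq. KNaC4H4O6
Reagents that add atoms: none
Why: Low-temperature half-reduction of a β-silyloxy ester with diisobutylaluminium hydride stops at the aluminium hemiacetal, which should release the aldehyde only on work-up; the aldehyde is used crude to avoid β-elimination.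

Step 4
Reactants: 4 (R)-3-(tert-butyldiphenylsilyloxy)tetradecanal; 5 1-(triphenylphosphoranylidene)propan-2-one
Product: 6 (R,E)-6-(tert-butyldiphenylsilyloxy)heptadec-3-en-2-one
Conditions: toluene, 80 °C
Reagents that add atoms: none
Why: Wittig olefination with the stabilised acetonyl ylide should give the (E)-enone under neutral conditions that do not eliminate the β-silyloxy group.

Step 5
Reactants: 6 (R,E)-6-(tert-butyldiphenylsilyloxy)heptadec-3-en-2-one; 7 dimethyl malonate
Product: 9 methyl 6-[(R)-2-(tert-butyldiphenylsilyloxy)tridecyl]-2,4-dioxocyclohexane-1-carboxylate (ring stereocentres uncontrolled, enolised), via Michael adduct 8 (not isolated)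
Conditions: 7 (1.5 equiv), NaOMe (1.3 equiv), MeOH/THF, 0 °C → rt, then 65 °C; cold 1 M HCl to pH 3
Reagents that add atoms: none
Why: Sodium dimethyl malonate adds in a Michael reaction to C4 of enone 6 (the future ring carbon C2 of the target) to give adduct 8; proton transfer then places the ketone enolate on its methyl side, this carbon attacks one malonate ester carbonyl in an intramolecular Claisen condensation, methoxide leaves, and deprotonation of the resulting β-diketone (a vinylogous acid) makes the sequence irreversible. The closest known reaction type is the malonate Michael–Claisen annulation of alkenyl methyl ketones to 6-substituted 2,4-dioxocyclohexanecarboxylates (dihydroresorcylates). The single ring closes in a 6-(enolendo)-exo-trig mode, since both enolate carbons (C3 and C4 of the new ring) lie inside it, and closure through the internal methylene enolate would give a four-membered ring and should not compete. The two new ring stereocentres (C1 and C6 of the cyclohexanedione) are under no useful control, C1 being epimerisable, and both are erased by the aromatisation of step 6, while the silyloxy-bearing carbon is untouched. The step needs chemoselectivity for conjugate addition over γ-deprotonation of 6 with vinylogous loss of silyloxide: the malonate anion is preformed and kept in excess so that little free methoxide meets the enone, the addition is run cold before heating, and once C4 is sp3 the elimination path is closed.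

Step 6
Reactants: 9 methyl 6-[(R)-2-(tert-butyldiphenylsilyloxy)tridecyl]-2,4-dioxocyclohexane-1-carboxylate
Product: 11 methyl 2,4-dihydroxy-6-[(R)-2-(tert-butyldiphenylsilyloxy)tridecyl]benzoate, via 3-bromo dione 10 (not isolated)
Conditions: Br2 (1.0 equiv), DMF, 0 °C; then 80 °C
Reagents that add atoms: none
Why: Bromination of the dione enol at C3 followed by thermal, HBr-mediated bromine migration and dehydrobromination is the established aromatisation of dihydroresorcylates to resorcylates; the temperature is held well below that at which demethylative decarboxylation sets in.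

Step 7
Reactants: 11 methyl 2,4-dihydroxy-6-[(R)-2-(tert-butyldiphenylsilyloxy)tridecyl]benzoate
Product: 12 methyl 2-hydroxy-4-methoxy-6-[(R)-2-(tert-butyldiphenylsilyloxy)tridecyl]benzoate (target numbering: C6–OH, C4–OMe, chain on C2)
Conditions: MeI (1.05 equiv), K2CO3 (1.1 equiv), acetone, rt
Reagents that add atoms: iodomethane, CI
Why: Williamson methylation should take the phenol para to the ester, which is the more acidic and unhindered one, while the ortho phenol is held in a hydrogen bond to the ester carbonyl.

Step 8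
Reactants: 12 methyl 2-hydroxy-4-methoxy-6-[(R)-2-(tert-butyldiphenylsilyloxy)tridecyl]benzoate
Product: 14 methyl 3,6-dihydroxy-4-methoxy-2-[(R)-2-(tert-butyldiphenylsilyloxy)tridecyl]benzoate, via aryl sulfate potassium salt 13 (not isolated)
Conditions: K2S2O8 (1.2 equiv), aq. NaOH, pyridine, 0 °C → rt; then aq. HCl (pH 1), Na2SO3, THF, 45 °C
Reagents that add atoms: potassium peroxodisulfate, [K+].[K+].[O-]S(=O)(=O)OOS(=O)(=O)[O-]
Why: In the Elbs persulfate oxidation the phenoxide attacks a peroxide oxygen through its para carbon (C3, the only para position), and the resulting aryl sulfate is hydrolysed by dilute acid; the reaction is established for 2-hydroxy-4-methoxyaryl carbonyl compounds, and the hindered, phenoxide-deactivated ester should resist the aqueous base.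

Step 9
Reactants: 14 methyl 3,6-dihydroxy-4-methoxy-2-[(R)-2-(tert-butyldiphenylsilyloxy)tridecyl]benzoate
Product: 15 methyl 3,6-bis(benzyloxy)-4-methoxy-2-[(R)-2-(tert-butyldiphenylsilyloxy)tridecyl]benzoate
Conditions: BnBr (2.5 equiv), K2CO3, Bu4NI (cat.), DMF, 60 °C, argon
Reagents that add atoms: benzyl bromide, BrCc1ccccc1
Why: Williamson benzylation of both phenols under exclusion of air protects the hydroquinone against oxidation and makes the ester reducible without quinone methide chemistry.

Step 10
Reactants: 15 methyl 3,6-bis(benzyloxy)-4-methoxy-2-[(R)-2-(tert-butyldiphenylsilyloxy)tridecyl]benzoate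
Product: 16 {3,6-bis(benzyloxy)-4-methoxy-2-[(R)-2-(tert-butyldiphenylsilyloxy)tridecyl]phenyl}methanol
Conditions: LiAlH4, THF, 0 → 40 °C; H2O, aq. NaOH work-up
Reagents that add atoms: none
Why: Hydride reduction with LiAlH4 should convert the di-ortho-substituted aryl ester into the benzylic alcohol and leave the silyl and benzyl ethers alone.

Step 11
Reactants: 16 {3,6-bis(benzyloxy)-4-methoxy-2-[(R)-2-(tert-butyldiphenylsilyloxy)tridecyl]phenyl}methanol
Product: 17 tert-butyl({(R)-1-[2,5-bis(benzyloxy)-3-methoxy-6-(methoxymethyl)phenyl]tridecan-2-yl}oxy)diphenylsilane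
Conditions: NaH, MeI, THF, 0 °C → rt
Reagents that add atoms: iodomethane, CI
Why: Williamson methylation masks the acid-labile, electron-rich benzylic alcohol as a methyl ether, so that C1 stays at the alcohol level while the side-chain oxygen is exchanged.

Step 12
Reactants: 17 tert-butyl({(R)-1-[2,5-bis(benzyloxy)-3-methoxy-6-(methoxymethyl)phenyl]tridecan-2-yl}oxy)diphenylsilane
Product: 18 (R)-1-[2,5-bis(benzyloxy)-3-methoxy-6-(methoxymethyl)phenyl]tridecan-2-ol
Conditions: Bu4NF, THF, rt → 45 °C; aq. NH4Cl
Reagents that add atoms: none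
Why: Fluoride cleaves the Si–O bond only, so the alcohol is released with its configuration intact and the alkyl and aryl ethers are unaffected.

Step 13
Reactants: 18 (R)-1-[2,5-bis(benzyloxy)-3-methoxy-6-(methoxymethyl)phenyl]tridecan-2-ol
Product: 19 (R)-1-[2,5-bis(benzyloxy)-3-methoxy-6-(methoxymethyl)phenyl]tridecan-2-yl acetate
Conditions: Ac2O, pyridine, DMAP (cat.), CH2Cl2, rt
Reagents that add atoms: acetic anhydride, CC(=O)OC(C)=O
Why: DMAP-catalysed acylation of the only free hydroxyl acylates at oxygen, so the stereocentre is retained.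

Step 14
Reactants: 19 (R)-1-[2,5-bis(benzyloxy)-3-methoxy-6-(methoxymethyl)phenyl]tridecan-2-yl acetate
Product: 20 (R)-1-[2,5-bis(benzyloxy)-6-formyl-3-methoxyphenyl]tridecan-2-yl acetate
Conditions: DDQ (1.3 equiv), CH2Cl2/pH 7 phosphate buffer, 0 °C → rt
Reagents that add atoms: water, O
Why: DDQ abstracts hydride from the benzylic ether carbon, which is activated by the ortho benzyloxy and para methoxy groups, and water converts the oxocarbenium ion through its hemiacetal into the aldehyde and methanol; this is the oxidative cleavage of dialkoxybenzyl ethers read from the arene side, and the acetate and the plain aryl benzyl ethers should not react.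

Step 15
Reactants: 20 (R)-1-[2,5-bis(benzyloxy)-6-formyl-3-methoxyphenyl]tridecan-2-yl acetate
Product: 21 (R)-1-(6-formyl-2,5-dihydroxy-3-methoxyphenyl)tridecan-2-yl acetate (CNP0112378.1)
Conditions: H2 (1 atm), 10% Pd/C, EtOAc, rt, stopped after uptake of 2 equiv
Reagents that add atoms: none
Why: Hydrogenolysis of the two aryl benzyl ethers in a neutral aprotic solvent should outrun reduction of the hindered, electron-rich aldehyde, which becomes hydrogen-bonded to the freed ortho phenol, and does not affect the acetate or the stereocentre.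

**Compound list**

1 | (R)-3-hydroxytetradecanoic acid | CCCCCCCCCCC[C@H](CC(=O)O)O | starting material
2 | methyl (R)-3-hydroxytetradecanoate | CCCCCCCCCCC[C@H](CC(=O)OC)O | intermediate
3 | methyl (R)-3-(tert-butyldiphenylsilyloxy)tetradecanoate | CCCCCCCCCCC[C@H](CC(=O)OC)O[Si](c1ccccc1)(c1ccccc1)C(C)(C)C | intermediate
4 | (R)-3-(tert-butyldiphenylsilyloxy)tetradecanal | CCCCCCCCCCC[C@H](CC=O)O[Si](c1ccccc1)(c1ccccc1)C(C)(C)C | intermediate
5 | 1-(triphenylphosphoranylidene)propan-2-one | CC(=O)C=P(c1ccccc1)(c1ccccc1)c1ccccc1 | starting material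
6 | (R,E)-6-(tert-butyldiphenylsilyloxy)heptadec-3-en-2-one | CCCCCCCCCCC[C@H](C/C=C/C(C)=O)O[Si](c1ccccc1)(c1ccccc1)C(C)(C)C | intermediate
7 | dimethyl malonate | COC(=O)CC(=O)OC | starting material
8 | dimethyl 2-[(6R)-6-(tert-butyldiphenylsilyloxy)-2-oxoheptadecan-4-yl]malonate (Michael adduct, both C4 epimers) | CCCCCCCCCCC[C@H](CC(CC(C)=O)C(C(=O)OC)C(=O)OC)O[Si](c1ccccc1)(c1ccccc1)C(C)(C)C | intermediate
9 | methyl 6-[(R)-2-(tert-butyldiphenylsilyloxy)tridecyl]-2,4-dioxocyclohexane-1-carboxylate (ring stereocentres uncontrolled) | COC(=O)C1C(=O)CC(=O)CC1C[C@H](O[Si](c1ccccc1)(c1ccccc1)C(C)(C)C)CCCCCCCCCCC | intermediate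
10 | methyl 3-bromo-6-[(R)-2-(tert-butyldiphenylsilyloxy)tridecyl]-2,4-dioxocyclohexane-1-carboxylate | COC(=O)C1C(=O)C(Br)C(=O)CC1C[C@H](O[Si](c1ccccc1)(c1ccccc1)C(C)(C)C)CCCCCCCCCCC | intermediate
11 | methyl 2,4-dihydroxy-6-[(R)-2-(tert-butyldiphenylsilyloxy)tridecyl]benzoate | COC(=O)c1c(O)cc(O)cc1C[C@H](O[Si](c1ccccc1)(c1ccccc1)C(C)(C)C)CCCCCCCCCCC | intermediate
12 | methyl 2-hydroxy-4-methoxy-6-[(R)-2-(tert-butyldiphenylsilyloxy)tridecyl]benzoate | COC(=O)c1c(O)cc(OC)cc1C[C@H](O[Si](c1ccccc1)(c1ccccc1)C(C)(C)C)CCCCCCCCCCC | intermediate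
13 | potassium salt of methyl 6-hydroxy-4-methoxy-3-(sulfooxy)-2-[(R)-2-(tert-butyldiphenylsilyloxy)tridecyl]benzoate | COC(=O)c1c(O)cc(OC)c(OS(=O)(=O)[O-])c1C[C@H](O[Si](c1ccccc1)(c1ccccc1)C(C)(C)C)CCCCCCCCCCC.[K+] | intermediate
14 | methyl 3,6-dihydroxy-4-methoxy-2-[(R)-2-(tert-butyldiphenylsilyloxy)tridecyl]benzoate | COC(=O)c1c(O)cc(OC)c(O)c1C[C@H](O[Si](c1ccccc1)(c1ccccc1)C(C)(C)C)CCCCCCCCCCC | intermediate
15 | methyl 3,6-bis(benzyloxy)-4-methoxy-2-[(R)-2-(tert-butyldiphenylsilyloxy)tridecyl]benzoate | COC(=O)c1c(OCc2ccccc2)cc(OC)c(OCc2ccccc2)c1C[C@H](O[Si](c1ccccc1)(c1ccccc1)C(C)(C)C)CCCCCCCCCCC | intermediate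
16 | {3,6-bis(benzyloxy)-4-methoxy-2-[(R)-2-(tert-butyldiphenylsilyloxy)tridecyl]phenyl}methanol | OCc1c(OCc2ccccc2)cc(OC)c(OCc2ccccc2)c1C[C@H](O[Si](c1ccccc1)(c1ccccc1)C(C)(C)C)CCCCCCCCCCC | intermediate
17 | tert-butyl({(R)-1-[2,5-bis(benzyloxy)-3-methoxy-6-(methoxymethyl)phenyl]tridecan-2-yl}oxy)diphenylsilane | COCc1c(OCc2ccccc2)cc(OC)c(OCc2ccccc2)c1C[C@H](O[Si](c1ccccc1)(c1ccccc1)C(C)(C)C)CCCCCCCCCCC | intermediate
18 | (R)-1-[2,5-bis(benzyloxy)-3-methoxy-6-(methoxymethyl)phenyl]tridecan-2-ol | COCc1c(OCc2ccccc2)cc(OC)c(OCc2ccccc2)c1C[C@H](O)CCCCCCCCCCC | intermediate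
19 | (R)-1-[2,5-bis(benzyloxy)-3-methoxy-6-(methoxymethyl)phenyl]tridecan-2-yl acetate | COCc1c(OCc2ccccc2)cc(OC)c(OCc2ccccc2)c1C[C@H](OC(C)=O)CCCCCCCCCCC | intermediate
20 | (R)-1-[2,5-bis(benzyloxy)-6-formyl-3-methoxyphenyl]tridecan-2-yl acetate | O=Cc1c(OCc2ccccc2)cc(OC)c(OCc2ccccc2)c1C[C@H](OC(C)=O)CCCCCCCCCCC | intermediate
21 | (R)-1-(6-formyl-2,5-dihydroxy-3-methoxyphenyl)tridecan-2-yl acetate (CNP0112378.1) | CCCCCCCCCCC[C@H](Cc1c(O)c(OC)cc(O)c1C=O)OC(C)=O | target

**Step count and risks**

Total step count: 15. Longest linear sequence: 15 steps (1 → 21).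

Steps most likely to fail:

Step 8. The peroxodisulfate may be consumed in radical side paths, attack at the doubly flanked para carbon may be slow so that conversion stays low, the product hydroquinone may be oxidised further, and the acid hydrolysis of the sulfate may start to cleave the silyl ether. The fallback sets out from 12 and replaces the direct hydroxylation by halogenation and C–B oxidation. Bromination with N-bromosuccinimide (MeCN, 0 °C) para to the phenol should give methyl 3-bromo-6-hydroxy-4-methoxy-2-[(R)-2-(tert-butyldiphenylsilyloxy)tridecyl]benzoate F1. Benzylation (BnBr, K2CO3, DMF) gives methyl 6-(benzyloxy)-3-bromo-4-methoxy-2-[(R)-2-(tert-butyldiphenylsilyloxy)tridecyl]benzoate F2. Miyaura borylation (B2pin2, Pd(OAc)2, 2-dicyclohexylphosphino-2',6'-dimethoxybiphenyl, KOAc, dioxane, 90 °C) gives methyl 6-(benzyloxy)-4-methoxy-3-(4,4,5,5-tetramethyl-1,3,2-dioxaborolan-2-yl)-2-[(R)-2-(tert-butyldiphenylsilyloxy)tridecyl]benzoate F3. Oxidation (NaBO3·4H2O, THF/H2O) gives methyl 6-(benzyloxy)-3-hydroxy-4-methoxy-2-[(R)-2-(tert-butyldiphenylsilyloxy)tridecyl]benzoate F4, and a second benzylation returns to the route at 15.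

Step 5. Methoxide may deprotonate the enone at its γ-carbon and expel the silyloxide in a vinylogous elimination before the malonate adds, or the adduct may revert by retro-Michael reaction faster than it cyclises. The fallback sets out from aldehyde 4 and builds the same open-chain adduct without an enone and without base. Knoevenagel condensation of 4 with dimethyl malonate 7 (TiCl4, pyridine, THF, 0 °C) gives dimethyl 2-[(R)-3-(tert-butyldiphenylsilyloxy)tetradecylidene]malonate F5. Mukaiyama–Michael addition of 2-(trimethylsilyloxy)propene (TiCl4, CH2Cl2, −78 °C) gives the adduct 8, now isolated. Separate Claisen cyclisation of 8 with NaOMe in MeOH at 65 °C returns to the route at 9.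

Step 6. The HBr set free may cleave the silyl ether, after which the freed alcohol would lactonise onto the ester, and bromine released in the equilibration may brominate the newly formed resorcinol ring. The fallback sets out from 9 and avoids both halogen and strong acid. Enol ether formation at the less hindered, non-chelated ketone (HC(OMe)3, MeOH, pyridinium p-toluenesulfonate cat., rt) gives methyl 4-methoxy-2-oxo-6-[(R)-2-(tert-butyldiphenylsilyloxy)tridecyl]cyclohex-3-ene-1-carboxylate F6. Dehydrogenation with DDQ (dioxane, 80 °C) aromatises this β-keto ester directly to 12, where the route is rejoined; compound 11 and step 7 are then not needed.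

**Further compounds**

F1 | step 8 | methyl 3-bromo-6-hydroxy-4-methoxy-2-[(R)-2-(tert-butyldiphenylsilyloxy)tridecyl]benzoate | COC(=O)c1c(O)cc(OC)c(Br)c1C[C@H](O[Si](c1ccccc1)(c1ccccc1)C(C)(C)C)CCCCCCCCCCC
F2 | step 8 | methyl 6-(benzyloxy)-3-bromo-4-methoxy-2-[(R)-2-(tert-butyldiphenylsilyloxy)tridecyl]benzoate | COC(=O)c1c(OCc2ccccc2)cc(OC)c(Br)c1C[C@H](O[Si](c1ccccc1)(c1ccccc1)C(C)(C)C)CCCCCCCCCCC
F3 | step 8 | methyl 6-(benzyloxy)-4-methoxy-3-(4,4,5,5-tetramethyl-1,3,2-dioxaborolan-2-yl)-2-[(R)-2-(tert-butyldiphenylsilyloxy)tridecyl]benzoate | COC(=O)c1c(OCc2ccccc2)cc(OC)c(B2OC(C)(C)C(C)(C)O2)c1C[C@H](O[Si](c1ccccc1)(c1ccccc1)C(C)(C)C)CCCCCCCCCCC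
F4 | step 8 | methyl 6-(benzyloxy)-3-hydroxy-4-methoxy-2-[(R)-2-(tert-butyldiphenylsilyloxy)tridecyl]benzoate | COC(=O)c1c(OCc2ccccc2)cc(OC)c(O)c1C[C@H](O[Si](c1ccccc1)(c1ccccc1)C(C)(C)C)CCCCCCCCCCC
F5 | step 5 | dimethyl 2-[(R)-3-(tert-butyldiphenylsilyloxy)tetradecylidene]malonate | CCCCCCCCCCC[C@H](CC=C(C(=O)OC)C(=O)OC)O[Si](c1ccccc1)(c1ccccc1)C(C)(C)C
F6 | step 6 | methyl 4-methoxy-2-oxo-6-[(R)-2-(tert-butyldiphenylsilyloxy)tridecyl]cyclohex-3-ene-1-carboxylate | COC(=O)C1C(=O)C=C(OC)CC1C[C@H](O[Si](c1ccccc1)(c1ccccc1)C(C)(C)C)CCCCCCCCCCC
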